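**Retrosynthetic overview**
1. Target ⇐ methacrylation of the 8-hydroxy lactone ⇐ desilylation of the O8-triethylsilyl macrolactone.
2. The ten-membered carbocycle and the γ-lactone are cut together at C6–C7: intramolecular CrCl2-mediated 2-(methoxycarbonyl)allylation of the C6 E-enal by a (Z)-2-(bromomethyl)enoate; C7 and C6 are set from C8.
3. Allyl bromide ⇐ Morita–Baylis–Hillman adduct ⇐ (8S)-α-silyloxy aldehyde ⇐ C7 aldehyde by a new organocatalytic α-silyloxylation.
4. 1,10-Epoxide (first stereocentres) ⇐ organocatalytic epoxidation of an α-branched E-enal ⇐ Wittig reaction of a geranyl-acetate-derived aldehyde with a formyl ylide.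
5. Ring order: oxirane first (step 4), then carbocycle and lactone in one operation (step 12).

Atom labels C1–C15 follow germacrane numbering (C1–C10 ring, C11–C13 on C7, C14 on C10, C15 on C4).
Assumption: the epi-quinidine-derived amine salt is taken to give the (2S,3R)-epoxy aldehyde in step 4; if the first run shows the opposite sense, the pseudo-enantiomeric epi-quinine-derived salt is used and nothing else changes.

Step 1
Reactants: 1 geranyl acetate
Product: 2 (2E)-3-methyl-6-oxohex-2-en-1-yl acetate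
Conditions: O3, CH2Cl2/pyridine, −78 °C (indicator end point); Me2S, −78 °C → rt
Reagents that add atoms: ozone, [O-][O+]=O
Why: Chemoselective ozonolysis, because the electron-rich 6,7-alkene is cleaved much faster than the 2,3-alkene deactivated by the allylic acetate, and reductive work-up gives the aldehyde with the E-alkene untouched.

Step 2
Reactants: 3 (pent-4-en-1-yl)triphenylphosphonium bromide; 4 ethyl formate
Product: 6 2-(triphenylphosphoranylidene)hex-5-enal, via pent-4-enylidene ylide 5 (not isolated)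
Conditions: NaN(SiMe3)2 (2.1 equiv), THF, −78 → 0 °C; HCO2Et, 0 °C → rt
Reagents that add atoms: none
Why: Ylide acylation, in which the non-stabilised ylide is C-formylated by ethyl formate and the β-oxophosphonium salt is deprotonated by the second equivalent of base to the formyl-stabilised ylide.

Step 3
Reactants: 2 (2E)-3-methyl-6-oxohex-2-en-1-yl acetate; 6 2-(triphenylphosphoranylidene)hex-5-enal
Product: 7 (2E,6E)-7-formyl-3-methylundeca-2,6,10-trien-1-yl acetate
Conditions: toluene, 100 °C, 24 h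
Reagents that add atoms: none
Why: Wittig olefination with an α-alkyl formyl-stabilised ylide, which gives the (E)-2-alkyl-2-enal (CHO trans to the C2 chain, side chain cis to it), the geometry needed for the cis-fused 1,10-epoxide.

Step 4
Reactants: 7 (2E,6E)-7-formyl-3-methylundeca-2,6,10-trien-1-yl acetate
Product: 8 (2S,3R)-3-[(3E)-5-acetoxy-3-methylpent-3-en-1-yl]-2-(but-3-en-1-yl)oxirane-2-carbaldehyde
Conditions: 9-amino(9-deoxy)epi-quinidine (10 mol%), CF3CO2H (20 mol%), 50% aq. H2O2 (1.5 equiv), dioxane, 40 °C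
Reagents that add atoms: hydrogen peroxide, OO
Why: Iminium-catalysed nucleophilic (Weitz–Scheffer type) epoxidation of an α-branched enal, in which the catalyst-bound hydroperoxide adds to C1 on one face of the E-iminium ion and the enamine closes onto O–O with retention of geometry, setting C1 and the quaternary C10 as the first stereocentres while the isolated alkenes do not react.

Step 5
Reactants: 8 (2S,3R)-3-[(3E)-5-acetoxy-3-methylpent-3-en-1-yl]-2-(but-3-en-1-yl)oxirane-2-carbaldehyde
Product: 10 (2E)-5-[(2R,3R)-3-(but-3-en-1-yl)-3-(hydroxymethyl)oxiran-2-yl]-3-methylpent-2-en-1-ol, via epoxy alcohol acetate 9 (not isolated)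
Conditions: NaBH4, MeOH, −20 °C; then K2CO3 (0.3 equiv), 0 °C
Reagents that add atoms: none
Why: Borohydride reduction of the aldehyde followed by carbonate-catalysed methanolysis of the allylic acetate, with no stereocentre touched and the trisubstituted 2,3-epoxy alcohol being the stable Payne isomer.

Step 6
Reactants: 10 (2E)-5-[(2R,3R)-3-(but-3-en-1-yl)-3-(hydroxymethyl)oxiran-2-yl]-3-methylpent-2-en-1-ol
Product: 11 (2E)-5-[(2R,3R)-3-(but-3-en-1-yl)-3-(hydroxymethyl)oxiran-2-yl]-3-methylpent-2-enal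
Conditions: MnO2 (20 equiv), CH2Cl2, rt
Reagents that add atoms: none
Why: Manganese dioxide oxidation is selective for the allylic primary alcohol (the epoxy carbinol is no longer allylic) and gives the E-enal, which also deactivates the C4=C5 alkene for the rest of the route.

Step 7
Reactants: 11 (2E)-5-[(2R,3R)-3-(but-3-en-1-yl)-3-(hydroxymethyl)oxiran-2-yl]-3-methylpent-2-enal
Product: 12 [(2R,3R)-2-(but-3-en-1-yl)-3-[(3E)-3-methyl-5-oxopent-3-en-1-yl]oxiran-2-yl]methyl acetate
Conditions: Ac2O, pyridine, DMAP (5 mol%), CH2Cl2, 0 °C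
Reagents that add atoms: acetic anhydride, CC(=O)OC(C)=O
Why: DMAP-catalysed acetylation of the only free hydroxyl installs the C14 acetate of the target.

Step 8
Reactants: 12 [(2R,3R)-2-(but-3-en-1-yl)-3-[(3E)-3-methyl-5-oxopent-3-en-1-yl]oxiran-2-yl]methyl acetate
Product: 14 [(2R,3R)-3-[(3E)-3-methyl-5-oxopent-3-en-1-yl]-2-(3-oxopropyl)oxiran-2-yl]methyl acetate, via vicinal diol 13 (not isolated)
Conditions: OsO4 (2 mol%), NaIO4 (4 equiv), 2,6-lutidine, dioxane/H2O (3:1), rt
Reagents that add atoms: osmium tetroxide, O=[Os](=O)(=O)=O; sodium periodate, [Na+].[O-]I(=O)(=O)=O; water, O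
Why: Lemieux–Johnson cleavage, in which OsO4 dihydroxylates the terminal alkene far faster than the electron-poor enal alkene and periodate cleaves the diol to the C7 aldehyde under buffered conditions that spare the epoxide.

Step 9
Reactants: 14 [(2R,3R)-3-[(3E)-3-methyl-5-oxopent-3-en-1-yl]-2-(3-oxopropyl)oxiran-2-yl]methyl acetate
Product: 15 [(2R,3R)-3-[(3E)-3-methyl-5-oxopent-3-en-1-yl]-2-[(2S)-3-oxo-2-(triethylsilyloxy)propyl]oxiran-2-yl]methyl acetate
Conditions: mCPBA, Et3SiCl, imidazole, CH2Cl2, −20 °C, 20 min (forms Et3SiOOC(O)C6H4-3-Cl); then 14, (S)-α,α-diphenylprolinol trimethylsilyl ether (10 mol%), hydroquinone (10 mol%), THF, 0 °C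
Reagents that add atoms: chlorotriethylsilane, CC[Si](CC)(CC)Cl; 3-chloroperoxybenzoic acid, OOC(=O)c1cccc(Cl)c1 (together they form triethylsilyl 3-chloroperoxybenzoate, CC[Si](CC)(CC)OOC(=O)c1cccc(Cl)c1, which transfers Et3SiO)
Why: Proposed new method: the E-enamine of the saturated aldehyde, shielded on one face by the (S)-diarylprolinol silyl ether, should attack the silylated peroxy oxygen of the silyl perester in an SN2 displacement at oxygen with 3-chlorobenzoate (the better leaving group) departing, giving the (8S)-α-silyloxy aldehyde directly; the closest known reaction types are the enamine-catalysed α-benzoyloxylation of aldehydes with dibenzoyl peroxide and the attack of carbon nucleophiles on the alkoxy oxygen of peresters or on bis(silyl) peroxides.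

Step 10
Reactants: 15 [(2R,3R)-3-[(3E)-3-methyl-5-oxopent-3-en-1-yl]-2-[(2S)-3-oxo-2-(triethylsilyloxy)propyl]oxiran-2-yl]methyl acetate; 16 methyl acrylate
Product: 17 methyl (4S)-5-[(2R,3R)-2-(acetoxymethyl)-3-[(3E)-3-methyl-5-oxopent-3-en-1-yl]oxiran-2-yl]-3-hydroxy-2-methylidene-4-(triethylsilyloxy)pentanoate (both C3 epimers)
Conditions: DABCO (1 equiv), methyl acrylate (10 equiv, neat), rt, 48 h
Reagents that add atoms: none
Why: Morita–Baylis–Hillman reaction, in which the DABCO–acrylate zwitterion adds to the activated α-silyloxy aldehyde (the β,β-disubstituted enal is inert) and the new carbinol centre at C7 need not be controlled because it is removed in the next step.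

Step 11
Reactants: 17 methyl (4S)-5-[(2R,3R)-2-(acetoxymethyl)-3-[(3E)-3-methyl-5-oxopent-3-en-1-yl]oxiran-2-yl]-3-hydroxy-2-methylidene-4-(triethylsilyloxy)pentanoate
Product: 18 methyl (2Z,4S)-5-[(2R,3R)-2-(acetoxymethyl)-3-[(3E)-3-methyl-5-oxopent-3-en-1-yl]oxiran-2-yl]-2-(bromomethyl)-4-(triethylsilyloxy)pent-2-enoate
Conditions: NBS, Me2S, CH2Cl2, −20 → 0 °C
Reagents that add atoms: N-bromosuccinimide, O=C1CCC(=O)N1Br
Why: Corey–Kim type activation of the allylic alcohol and SN2′ displacement by bromide gives the rearranged (Z)-2-(bromomethyl)enoate, the thermodynamically preferred geometry with C8 trans to the ester.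

Step 12
Reactants: 18 methyl (2Z,4S)-5-[(2R,3R)-2-(acetoxymethyl)-3-[(3E)-3-methyl-5-oxopent-3-en-1-yl]oxiran-2-yl]-2-(bromomethyl)-4-(triethylsilyloxy)pent-2-enoate
Product: 20 (1R,6R,7S,8S,10R)-14-acetoxy-1,10-epoxy-8-(triethylsilyloxy)germacra-4E,11(13)-dien-12,6-olide, via macrocyclic hydroxy ester 19 (not isolated)
Conditions: CrCl2 (8 equiv), THF/DMF (5:1), 0.003 M, syringe-pump addition, rt; aq. NH4Cl
Reagents that add atoms: none
Why: Intramolecular Nozaki–Hiyama (chromium Barbier) 2-(alkoxycarbonyl)allylation, in which the allylchromium adds through C7 to the enal in a chair transition state where allylic strain keeps H8 in the alkene plane so the tether (C9) delivers the aldehyde anti to OSiEt3 (setting C7), the ring-constrained chair gives the 6,7-anti adduct (setting C6) and its chromium alkoxide lactonises to the trans-lactone, by analogy with chromium- or zinc-mediated closures of related germacranolides.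

Step 13
Reactants: 20 (1R,6R,7S,8S,10R)-14-acetoxy-1,10-epoxy-8-(triethylsilyloxy)germacra-4E,11(13)-dien-12,6-olide
Product: 21 (1R,6R,7R,8S,10R)-14-acetoxy-1,10-epoxy-8-hydroxygermacra-4E,11(13)-dien-12,6-olide
Conditions: HF·pyridine, pyridine, THF, 0 °C
Reagents that add atoms: none
Why: Fluoride-mediated cleavage of the secondary triethylsilyl ether under pyridine-buffered conditions chosen to leave the epoxide, acetate and α-methylene lactone intact (the C7 descriptor changes only because the CIP ranking changes).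

Step 14
Reactants: 21 (1R,6R,7R,8S,10R)-14-acetoxy-1,10-epoxy-8-hydroxygermacra-4E,11(13)-dien-12,6-olide
Product: 22 (1R,6R,7R,8S,10R)-14-acetoxy-1,10-epoxy-8-(methacryloyloxy)germacra-4E,11(13)-dien-12,6-olide (CNP0150481.4)
Conditions: methacrylic anhydride, Et3N, DMAP (10 mol%), CH2Cl2, 0 °C → rt
Reagents that add atoms: methacrylic anhydride, CC(=C)C(=O)OC(=O)C(C)=C
Why: DMAP-catalysed acylation (Steglich-type) of the 8-hydroxyl with retention at C8 gives the target.

**Compound list**
1 | geranyl acetate, (2E)-3,7-dimethylocta-2,6-dien-1-yl acetate | CC(C)=CCC/C(C)=C/COC(C)=O | starting material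
2 | (2E)-3-methyl-6-oxohex-2-en-1-yl acetate | O=CCC/C(C)=C/COC(C)=O | intermediate
3 | (pent-4-en-1-yl)triphenylphosphonium bromide | C=CCCC[P+](c1ccccc1)(c1ccccc1)c1ccccc1.[Br-] | starting material
4 | ethyl formate | CCOC=O | starting material
5 | pent-4-enylidene(triphenyl)phosphorane | C=CCCC=P(c1ccccc1)(c1ccccc1)c1ccccc1 | intermediate
6 | 2-(triphenylphosphoranylidene)hex-5-enal | C=CCCC(C=O)=P(c1ccccc1)(c1ccccc1)c1ccccc1 | intermediate
7 | (2E,6E)-7-formyl-3-methylundeca-2,6,10-trien-1-yl acetate | C=CCC/C(C=O)=C\CC/C(C)=C/COC(C)=O | intermediate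
8 | (2S,3R)-3-[(3E)-5-acetoxy-3-methylpent-3-en-1-yl]-2-(but-3-en-1-yl)oxirane-2-carbaldehyde | C=CCC[C@]1(C=O)O[C@@H]1CC/C(C)=C/COC(C)=O | intermediate
9 | (2E)-5-[(2R,3R)-3-(but-3-en-1-yl)-3-(hydroxymethyl)oxiran-2-yl]-3-methylpent-2-en-1-yl acetate | C=CCC[C@]1(CO)O[C@@H]1CC/C(C)=C/COC(C)=O | intermediate
10 | (2E)-5-[(2R,3R)-3-(but-3-en-1-yl)-3-(hydroxymethyl)oxiran-2-yl]-3-methylpent-2-en-1-ol | C=CCC[C@]1(CO)O[C@@H]1CC/C(C)=C/CO | intermediate
11 | (2E)-5-[(2R,3R)-3-(but-3-en-1-yl)-3-(hydroxymethyl)oxiran-2-yl]-3-methylpent-2-enal | C=CCC[C@]1(CO)O[C@@H]1CC/C(C)=C/C=O | intermediate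
12 | [(2R,3R)-2-(but-3-en-1-yl)-3-[(3E)-3-methyl-5-oxopent-3-en-1-yl]oxiran-2-yl]methyl acetate | C=CCC[C@]1(COC(C)=O)O[C@@H]1CC/C(C)=C/C=O | intermediate
13 | [(2R,3R)-2-(3,4-dihydroxybutyl)-3-[(3E)-3-methyl-5-oxopent-3-en-1-yl]oxiran-2-yl]methyl acetate (both carbinol epimers) | OCC(O)CC[C@]1(COC(C)=O)O[C@@H]1CC/C(C)=C/C=O | intermediate
14 | [(2R,3R)-3-[(3E)-3-methyl-5-oxopent-3-en-1-yl]-2-(3-oxopropyl)oxiran-2-yl]methyl acetate | O=CCC[C@]1(COC(C)=O)O[C@@H]1CC/C(C)=C/C=O | intermediate
15 | [(2R,3R)-3-[(3E)-3-methyl-5-oxopent-3-en-1-yl]-2-[(2S)-3-oxo-2-(triethylsilyloxy)propyl]oxiran-2-yl]methyl acetate | O=C[C@@H](O[Si](CC)(CC)CC)C[C@]1(COC(C)=O)O[C@@H]1CC/C(C)=C/C=O | intermediate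
16 | methyl acrylate | C=CC(=O)OC | starting material
17 | methyl (4S)-5-[(2R,3R)-2-(acetoxymethyl)-3-[(3E)-3-methyl-5-oxopent-3-en-1-yl]oxiran-2-yl]-3-hydroxy-2-methylidene-4-(triethylsilyloxy)pentanoate (both C3 epimers) | C=C(C(=O)OC)C(O)[C@@H](O[Si](CC)(CC)CC)C[C@]1(COC(C)=O)O[C@@H]1CC/C(C)=C/C=O | intermediate
18 | methyl (2Z,4S)-5-[(2R,3R)-2-(acetoxymethyl)-3-[(3E)-3-methyl-5-oxopent-3-en-1-yl]oxiran-2-yl]-2-(bromomethyl)-4-(triethylsilyloxy)pent-2-enoate | BrC/C(C(=O)OC)=C\[C@@H](O[Si](CC)(CC)CC)C[C@]1(COC(C)=O)O[C@@H]1CC/C(C)=C/C=O | intermediate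
19 | methyl (1R,6R,7S,8S,10R)-14-acetoxy-1,10-epoxy-6-hydroxy-8-(triethylsilyloxy)germacra-4E,11(13)-dien-12-oate | CC[Si](CC)(CC)O[C@H]1C[C@]2(COC(C)=O)O[C@@H]2CC/C(C)=C/[C@@H](O)[C@@H]1C(=C)C(=O)OC | intermediate
20 | (1R,6R,7S,8S,10R)-14-acetoxy-1,10-epoxy-8-(triethylsilyloxy)germacra-4E,11(13)-dien-12,6-olide | CC[Si](CC)(CC)O[C@H]1C[C@]2(COC(C)=O)O[C@@H]2CC/C(C)=C/[C@H]2OC(=O)C(=C)[C@H]12 | intermediate
21 | (1R,6R,7R,8S,10R)-14-acetoxy-1,10-epoxy-8-hydroxygermacra-4E,11(13)-dien-12,6-olide | O[C@H]1C[C@]2(COC(C)=O)O[C@@H]2CC/C(C)=C/[C@H]2OC(=O)C(=C)[C@H]12 | intermediate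
22 | (1R,6R,7R,8S,10R)-14-acetoxy-1,10-epoxy-8-(methacryloyloxy)germacra-4E,11(13)-dien-12,6-olide | C=C(C)C(=O)O[C@H]1C[C@]2(COC(C)=O)O[C@@H]2CC/C(C)=C/[C@H]2OC(=O)C(=C)[C@H]12 | target

**Step count and risks**
Total step count: 14. Longest linear sequence: 13 (steps 1 and 3–14 from geranyl acetate; equally steps 2–14 from the phosphonium salt).

The three steps most likely to fail are steps 9, 12 and 10.

Step 9 (the proposed new α-silyloxylation) may fail because the enamine could attack the acyl-side oxygen of the perester, or because the reagent could silylate or oxidise the amine catalyst. The fallback uses known chemistry, sets out from 14 and returns at 15. D-Proline-catalysed α-aminoxylation with nitrosobenzene (CHCl3, 4 °C) followed by NaBH4 at −78 °C (the enal survives) gives [(2R,3R)-2-[(2S)-3-hydroxy-2-(phenylaminooxy)propyl]-3-[(3E)-3-methyl-5-oxopent-3-en-1-yl]oxiran-2-yl]methyl acetate F1. N–O cleavage with CuSO4·5H2O in MeOH gives [(2R,3R)-2-[(2S)-2,3-dihydroxypropyl]-3-[(3E)-3-methyl-5-oxopent-3-en-1-yl]oxiran-2-yl]methyl acetate F2. Et3SiOTf and 2,6-lutidine give [(2R,3R)-2-[(2S)-2,3-bis(triethylsilyloxy)propyl]-3-[(3E)-3-methyl-5-oxopent-3-en-1-yl]oxiran-2-yl]methyl acetate F3. Swern conditions ((COCl)2, DMSO, Et3N, −78 → −30 °C) oxidise only the primary silyl ether and give 15.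

Step 12 (macrocyclisation) may give oligomers or the 6-epi cis-lactone; a Lewis-acid-triggered transannular opening of the epoxide is also possible. The fallback changes the way the allyl nucleophile is made, sets out from 17 and returns at 20. Acetylation (Ac2O, DMAP) gives methyl (4S)-3-acetoxy-5-[(2R,3R)-2-(acetoxymethyl)-3-[(3E)-3-methyl-5-oxopent-3-en-1-yl]oxiran-2-yl]-2-methylidene-4-(triethylsilyloxy)pentanoate F4. Pd(PPh3)4 (5 mol%) and Et2Zn in THF at 0.003 M turn the π-allylpalladium into an allylzinc species that adds through C7 to the enal (umpolung allylation), and lactonisation then gives 20.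

Step 10 (Morita–Baylis–Hillman) may be slow on the hindered α-silyloxy aldehyde, with partial C8 epimerisation or an O8→O7 silyl shift under the amine. The fallback sets out from 15 and returns at 17 without a new compound (F0). [1-(Methoxycarbonyl)vinyl]diisobutylaluminium, preformed from methyl propiolate and i-Bu2AlH with HMPA in THF at 0 °C, is added at −78 °C, where the saturated α-silyloxy aldehyde should react before the β,β-disubstituted enal.

**Further compounds**
F1 | step 9 | [(2R,3R)-2-[(2S)-3-hydroxy-2-(phenylaminooxy)propyl]-3-[(3E)-3-methyl-5-oxopent-3-en-1-yl]oxiran-2-yl]methyl acetate | OC[C@@H](ONc1ccccc1)C[C@]1(COC(C)=O)O[C@@H]1CC/C(C)=C/C=O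
F2 | step 9 | [(2R,3R)-2-[(2S)-2,3-dihydroxypropyl]-3-[(3E)-3-methyl-5-oxopent-3-en-1-yl]oxiran-2-yl]methyl acetate | OC[C@@H](O)C[C@]1(COC(C)=O)O[C@@H]1CC/C(C)=C/C=O
F3 | step 9 | [(2R,3R)-2-[(2S)-2,3-bis(triethylsilyloxy)propyl]-3-[(3E)-3-methyl-5-oxopent-3-en-1-yl]oxiran-2-yl]methyl acetate | CC[Si](CC)(CC)OC[C@@H](O[Si](CC)(CC)CC)C[C@]1(COC(C)=O)O[C@@H]1CC/C(C)=C/C=O
F0 | step 10 | none | none
F4 | step 12 | methyl (4S)-3-acetoxy-5-[(2R,3R)-2-(acetoxymethyl)-3-[(3E)-3-methyl-5-oxopent-3-en-1-yl]oxiran-2-yl]-2-methylidene-4-(triethylsilyloxy)pentanoate | C=C(C(=O)OC)C(OC(C)=O)[C@@H](O[Si](CC)(CC)CC)C[C@]1(COC(C)=O)O[C@@H]1CC/C(C)=C/C=O
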